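- Ask first where the first product stops, for the double product is built from it.

| setting | south-west | birch | larch | oak |
|---|---|---|---|---|
| substrate | 13 mM | 20 mM | 20 mM | 20 mM |
| partner | 2 equiv | 2.00 equiv | 1.20 equiv | 4.00 equiv |
| remark | run made earlier |  |  |  |
| time |  | 8.0 h | 8.0 h | 8.0 h |

- south-west (time / h: double product / %, first product / %): 0.333: 0.1, 1.9; 1.00: 0, 4.8; 1.50: 0.4, 6.2; 2.50: 0.8, 7.4; 4.00: 2.3, 8.3; 5.00: 3.7, 9.1

(scatter of a reading: 0.5 percentage points)

- which of these holds the largest part of the substrate at the end of birch (double product / triple product / first product / tetra adduct / substrate)
- which of these holds the largest part of the substrate at the end of larch (double product / triple product / first product / tetra adduct / substrate)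
- which of these holds the largest part of the substrate at the end of oak (double product / triple product / first product / tetra adduct / substrate)
- final double product in larch, as a percentage of the substrate charged

- percentages count the substrate that a species holds: one side product counts as two
- steps that have been proposed: substrate + partner -> first product; partner + first product -> double product; partner + double product -> triple product; partner + triple product -> tetra adduct; substrate + first product -> side product

- In south-west the first product gains 4.8 % by 1.00 h, but later, from 2.50 h to 5.00 h, it gains less: 1.7 percentage points.
- I read this as a resting state, and I assume its main loss is the step with substrate. Substrate then cancels from the balance of the first product, and the level of first product follows the partner concentration.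
- On that assumption the rate of double product goes with partner concentration squared, and its percentage is that amount divided by the substrate charged.
- Substrate: going from 13 mM to 20 mM with partner concentration and time held multiplies the percentage by 0.650.
- Partner: larch holds 24.0 mM against 26.0 mM, a factor of 0.852 once squared.
- Together they give 0.554 for larch. I call this the reach: charged partner concentration squared over substrate charged, measured against south-west at the same time.
- Time: the last south-west readings of double product, each good to 0.5 points, continued straight to 8.0 h, give an estimate of 7.18 % for south-west.
- My larch reckoning is therefore 3.98 %. The same reckoning gives 11.0 % for birch and 44.2 % for oak, and I trust the oak line least.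
- The forecast names substrate for birch, substrate for larch and double product for oak, saying “the double product probably leads if later steps are not much faster”. It puts larch at 3.3 %, within 2 % to 5 %, lower than my figure.
- The flask gives substrate in birch, substrate in larch and double product in oak, with 3.48 % of double product in larch.

    substrate + partner → first product (k = 7.09 × 10⁻⁴ L mol⁻¹ s⁻¹)
    partner + first product → double product (k = 0.00120 L mol⁻¹ s⁻¹)
    partner + double product → triple product (k = 7.58 × 10⁻⁵ L mol⁻¹ s⁻¹)
    partner + triple product → tetra adduct (k = 0.00173 L mol⁻¹ s⁻¹)
    substrate + first product → side product (k = 0.0102 L mol⁻¹ s⁻¹)

- In larch the double product has a half-life of 110 h by the path to triple product alone, the other concentrations as charged, long against 8.0 h, and triple product stands at 0.0525 % at the end. Now take larch with 8.0 mM of substrate and the same equivalents and time. Its reach falls to 0.222, so larch's result scales to 1.39 %. That flask gives 1.30 %.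

(Readings and results were generated by integration for substances that don't exist, and the scatter is random.)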